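**Plan**
- Retrosynthesis cuts, in order: the acetate C–O bond; the bond between the carbinol carbon and the trisubstituted alkene (alkenylzinc plus arylacetaldehyde); C4a=C5 of the five-membered ring, which opens the bicycle to a 4-pyranone carrying a but-2-enal arm; the pyranone–alkenyl bond (Stille); and the pyranone ring itself (methyl ketone plus two one-carbon units).
- Enabling feature: in cyclopenta[c]pyran numbering the core is a 4-alkylidene-4H-pyran (C4a=C5), and C5 is the γ-carbon of the enal at C7. The ring C4a–C5–C6–C7–C7a can therefore be closed by condensing that γ-carbon onto the carbonyl carbon of a 3,5-disubstituted 4-pyranone.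
- Forward order: pyranone ring first, then iodination, Stille coupling and oxidation to the enal, then closure of the cyclopentadiene ring through the 4-methoxypyrylium salt, then acetal hydrolysis, attachment of the terpenoid chain and acetylation.
- Stereochemistry: the single (S) centre comes from ligand-controlled addition of an (E)-alkenylzinc to the aliphatic aldehyde; the (E)-alkene comes from syn-methylalumination of a terminal alkyne.

Key step: step 7

Remark: the carbinol carbon is read from the SMILES as (S) (O > alkenyl > CH2-aryl > H) and the side-chain alkene as (E). The facial sense assigned to the amino-alcohol ligand in step 11 follows the usual model for this ligand class and would be confirmed on the product.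

**Route**

Step 1
Reactants: 1 5,5-dimethoxypentan-2-one; 2 N,N-dimethylformamide dimethyl acetal
Product: 3 (E)-1-(dimethylamino)-6,6-dimethoxyhex-1-en-3-one
Conditions: neat 2 (3 equiv), 100 °C
Reagents that add atoms: none
Why: Enaminone formation from a methyl ketone and an amide acetal occurs at the less hindered methyl group under neutral conditions that leave the acetal alone; any methylene isomer would converge on the same pyranone in step 2.

Step 2
Reactants: 3 (E)-1-(dimethylamino)-6,6-dimethoxyhex-1-en-3-one
Product: 5 3-(2,2-dimethoxyethyl)-4H-pyran-4-one, via hydroxymethylene enaminone 4 (not isolated)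
Conditions: KOtBu, HCO2Et, THF, 0 → 23 °C; then AcOH, 45 °C
Reagents that add atoms: ethyl formate, CCOC=O
Why: Claisen formylation at the only enolisable carbon followed by acid-promoted addition of the enol oxygen to the enaminone β-carbon with loss of dimethylamine is the established enaminone route to 4-pyranones; acetic acid protonates the vinylogous amide but should be too weak to ionise the dimethyl acetal.

Step 3
Reactants: 5 3-(2,2-dimethoxyethyl)-4H-pyran-4-one
Product: 6 3-(2,2-dimethoxyethyl)-5-iodo-4H-pyran-4-one
Conditions: I2, PhI(OCOCF3)2, pyridine, CH2Cl2, 23 °C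
Reagents that add atoms: iodine, [I][I]
Why: Electrophilic iodination of the vinylogous ester by the hypoiodite formed in situ should occur at C5, the only free carbon α to the carbonyl and β to the ring oxygen, and pyridine keeps the medium non-acidic for the acetal.

Step 4
Reactants: 7 but-2-yn-1-ol
Product: 8 (E)-2-(tributylstannyl)but-2-en-1-ol
Conditions: Bu3SnH, Pd(PPh3)2Cl2 (cat.), THF, 0 → 23 °C
Reagents that add atoms: tributyltin hydride, CCCC[SnH](CCCC)CCCC
Why: Palladium-catalysed syn-hydrostannation of a propargylic alcohol places tin mainly on the carbon next to the hydroxymethyl group with hydrogen cis to it, which fixes the (E)-stannane; the distal regioisomer should be removable by chromatography.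

Step 5
Reactants: 6 3-(2,2-dimethoxyethyl)-5-iodo-4H-pyran-4-one; 8 (E)-2-(tributylstannyl)but-2-en-1-ol
Product: 9 3-(2,2-dimethoxyethyl)-5-[(Z)-1-hydroxybut-2-en-2-yl]-4H-pyran-4-one
Conditions: Pd(PPh3)4 (cat.), CuI, CsF, DMF, 45 °C
Reagents that add atoms: none
Why: Stille coupling with copper iodide and fluoride acceleration suits hindered α-substituted alkenylstannanes and 3-iodo-4-pyranones, retains the alkene geometry and tolerates the free alcohol and the acetal.

Step 6
Reactants: 9 3-(2,2-dimethoxyethyl)-5-[(Z)-1-hydroxybut-2-en-2-yl]-4H-pyran-4-one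
Product: 10 (Z)-2-[5-(2,2-dimethoxyethyl)-4-oxo-4H-pyran-3-yl]but-2-enal
Conditions: MnO2, CH2Cl2, 23 °C
Reagents that add atoms: none
Why: MnO2 oxidises the allylic alcohol selectively to the enal without touching the acetal or the pyranone, and any E/Z drift is harmless because step 7 converges from either isomer.

Step 7
Reactants: 10 (Z)-2-[5-(2,2-dimethoxyethyl)-4-oxo-4H-pyran-3-yl]but-2-enal
Product: 13 4-(2,2-dimethoxyethyl)cyclopenta[c]pyran-7-carbaldehyde, via 4-methoxypyrylium triflate 11 (not isolated), via 4a-methoxy dihydro adduct 12 (not isolated)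
Conditions: MeOTf, 2,6-di-tert-butyl-4-methylpyridine (0.1 equiv), CH2Cl2, 0 → 23 °C; then iPr2NEt (3 equiv), −40 → 23 °C
Reagents that add atoms: none
Why: Proposed new method: MeOTf alkylates the most basic oxygen, the pyranone carbonyl, to give pyrylium salt 11; iPr2NEt then removes a γ-proton from the enal methyl group, the terminal carbon of the dienolate (C5) bonds to the pyrylium γ-carbon (C4a), and adduct 12 ionises back to a ring-fused pyrylium and loses a C5 proton, so that methanol is expelled and the aromatic ten-π-electron anhydrobase 13 results. The closest known reaction type is the intermolecular condensation of 4-pyranones or 4-alkoxypyrylium salts with C–H acids to give 4-ylidene-4H-pyrans; the intramolecular, vinylogous version is new. The five-membered ring (C4a, C5, C6, C7, C7a) closes by a thermally allowed disrotatory six-electron electrocyclisation over these five centres, formally 5-endo at the pyrylium C4a–C7a bond, and rotation about C6–C7 in the dienolate lets either enal geometry reach the reactive conformer. No stereocentre remains, because the C4a centre of 12 is lost on elimination. The step needs closure at the γ-carbon C4a and not at the α-carbon C1, and this is secured because only the C4a adduct carries a leaving group and can aromatise irreversibly, whereas the C1 adduct (a 2H-pyran without a leaving group) and the mixed ketal from attack of the dienolate oxygen can both revert to the pyrylium dienolate; attack through the dienolate α-carbon would need a three-membered ring. Ring opening of the 2,6-unsubstituted pyrylium is avoided by using only hindered, non-nucleophilic amines, and the pyridine buffer keeps triflic acid away from the acetal.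

Step 8
Reactants: 13 4-(2,2-dimethoxyethyl)cyclopenta[c]pyran-7-carbaldehyde
Product: 14 2-(7-formylcyclopenta[c]pyran-4-yl)acetaldehyde
Conditions: 1 M aq. HCl, THF, 0 → 23 °C; used crude at once
Reagents that add atoms: water, O
Why: Acid-catalysed hydrolysis of a dimethyl acetal; 7-formylcyclopenta[c]pyrans are the stable end point of acid treatment of related iridoid systems, so the chromophore should tolerate dilute acid.

Step 9
Reactants: 15 5-bromo-2-methylpent-2-ene
Product: 16 6-methylhept-5-en-1-yne
Conditions: HC≡CLi·H2NCH2CH2NH2, DMSO, 10 → 23 °C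
Reagents that add atoms: lithium acetylide ethylenediamine complex, [Li]C#C.NCCN
Why: SN2 alkylation of lithium acetylide by a primary homoallylic bromide in DMSO is a standard route to terminal alkynes.

Step 10
Reactants: 16 6-methylhept-5-en-1-yne
Product: 18 (E)-1-iodo-2,6-dimethylhepta-1,5-diene, via alkenyldimethylalane 17 (not isolated)
Conditions: AlMe3, Cp2ZrCl2 (cat.), CH2Cl2, 0 → 23 °C; then I2, THF, −30 → 0 °C
Reagents that add atoms: trimethylaluminium, C[Al](C)C; iodine, [I][I]
Why: Negishi carboalumination adds methyl and aluminium syn across the terminal alkyne with methyl on the internal carbon, and iodinolysis with retention gives the (E)-2-methylalkenyl iodide while the remote trisubstituted alkene stays inert.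

Step 11
Reactants: 18 (E)-1-iodo-2,6-dimethylhepta-1,5-diene; 14 2-(7-formylcyclopenta[c]pyran-4-yl)acetaldehyde
Product: 21 (S,E)-4-(2-hydroxy-4,8-dimethylnona-3,7-dien-1-yl)cyclopenta[c]pyran-7-carbaldehyde, via alkenyllithium 19 (not isolated), via alkenyl(ethyl)zinc 20 (not isolated)
Conditions: 18 (1.3 equiv), t-BuLi, Et2O, −78 °C; EtZnCl (from Et2Zn + ZnCl2); TEEDA, (+)-MIB (10 mol%); then 14, toluene, −20 °C
Reagents that add atoms: none
Why: Amino-alcohol-catalysed addition of an alkenyl(ethyl)zinc to an aldehyde transfers the alkenyl group with retention of its E geometry; since the (2S)-ligand of this class delivers to the Si face, (2R)-(+)-MIB should deliver to the Re face of the aliphatic aldehyde and set the (S)-carbinol, TEEDA sequestering the lithium salts that cause racemic background addition, while the C7 formyl group, a vinylogous formate on an electron-rich ring, should be far less electrophilic towards a near-stoichiometric zinc reagent at low temperature.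

Step 12
Reactants: 21 (S,E)-4-(2-hydroxy-4,8-dimethylnona-3,7-dien-1-yl)cyclopenta[c]pyran-7-carbaldehyde
Product: 22 (S,E)-1-(7-formylcyclopenta[c]pyran-4-yl)-4,8-dimethylnona-3,7-dien-2-yl acetate
Conditions: Ac2O, pyridine, DMAP (cat.), CH2Cl2, 0 → 23 °C
Reagents that add atoms: acetic anhydride, CC(=O)OC(C)=O
Why: DMAP-catalysed O-acetylation of the secondary allylic alcohol does not touch the C–O bond of the stereocentre, so the (S) configuration is retained.

**Compound list**

1 | 5,5-dimethoxypentan-2-one | CC(=O)CCC(OC)OC | starting material
2 | N,N-dimethylformamide dimethyl acetal | COC(OC)N(C)C | starting material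
3 | (E)-1-(dimethylamino)-6,6-dimethoxyhex-1-en-3-one | CN(C)/C=C/C(=O)CCC(OC)OC | intermediate
4 | 1-(dimethylamino)-4-(hydroxymethylidene)-6,6-dimethoxyhex-1-en-3-one (not isolated) | CN(C)/C=C/C(=O)C(=CO)CC(OC)OC | intermediate
5 | 3-(2,2-dimethoxyethyl)-4H-pyran-4-one | COC(OC)Cc1coccc1=O | intermediate
6 | 3-(2,2-dimethoxyethyl)-5-iodo-4H-pyran-4-one | COC(OC)Cc1cocc(I)c1=O | intermediate
7 | but-2-yn-1-ol | CC#CCO | starting material
8 | (E)-2-(tributylstannyl)but-2-en-1-ol | C/C=C(\CO)[Sn](CCCC)(CCCC)CCCC | intermediate
9 | 3-(2,2-dimethoxyethyl)-5-[(Z)-1-hydroxybut-2-en-2-yl]-4H-pyran-4-one | COC(OC)Cc1cocc(/C(CO)=C/C)c1=O | intermediate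
10 | (Z)-2-[5-(2,2-dimethoxyethyl)-4-oxo-4H-pyran-3-yl]but-2-enal | COC(OC)Cc1cocc(/C(C=O)=C/C)c1=O | intermediate
11 | 3-(2,2-dimethoxyethyl)-4-methoxy-5-[(Z)-1-oxobut-2-en-2-yl]pyrylium triflate (not isolated) | COC(OC)Cc1c[o+]cc(/C(C=O)=C/C)c1OC.[O-]S(=O)(=O)C(F)(F)F | intermediate
12 | 4-(2,2-dimethoxyethyl)-4a-methoxy-4a,5-dihydrocyclopenta[c]pyran-7-carbaldehyde (not isolated) | COC(OC)CC1=COC=C2C(C=O)=CCC12OC | intermediate
13 | 4-(2,2-dimethoxyethyl)cyclopenta[c]pyran-7-carbaldehyde | COC(OC)Cc1cocc2c(C=O)ccc1-2 | intermediate
14 | 2-(7-formylcyclopenta[c]pyran-4-yl)acetaldehyde | O=CCc1cocc2c(C=O)ccc1-2 | intermediate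
15 | 5-bromo-2-methylpent-2-ene | CC(C)=CCCBr | starting material
16 | 6-methylhept-5-en-1-yne | C#CCCC=C(C)C | intermediate
17 | [(E)-2,6-dimethylhepta-1,5-dien-1-yl]dimethylalane (not isolated) | C[Al](C)/C=C(\C)CCC=C(C)C | intermediate
18 | (E)-1-iodo-2,6-dimethylhepta-1,5-diene | I/C=C(\C)CCC=C(C)C | intermediate
19 | [(E)-2,6-dimethylhepta-1,5-dien-1-yl]lithium (not isolated) | [Li]/C=C(\C)CCC=C(C)C | intermediate
20 | [(E)-2,6-dimethylhepta-1,5-dien-1-yl](ethyl)zinc (not isolated) | CC[Zn]/C=C(\C)CCC=C(C)C | intermediate
21 | (S,E)-4-(2-hydroxy-4,8-dimethylnona-3,7-dien-1-yl)cyclopenta[c]pyran-7-carbaldehyde | O[C@H](/C=C(\C)CCC=C(C)C)Cc1cocc2c(C=O)ccc1-2 | intermediate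
22 | (S,E)-1-(7-formylcyclopenta[c]pyran-4-yl)-4,8-dimethylnona-3,7-dien-2-yl acetate | CC(=O)O[C@H](/C=C(\C)CCC=C(C)C)Cc1cocc2c(C=O)ccc1-2 | target

**Step count**

Total: 12 steps. Longest linear sequence: 9 steps (steps 1, 2, 3, 5, 6, 7, 8, 11, 12).

**Steps most likely to fail**

Step 7. The dienolate may close on the pyrylium α-carbon, the unsubstituted pyrylium ring may be opened by base before the slow γ-deprotonation occurs, or the acetal may be lost to adventitious triflic acid. The fallback uses known reactions only and reverses the polarity, closing the ring at C6=C7 by an aldol condensation; it sets out from iodopyranone 6 and comes back at dialdehyde 14. Stille coupling of 6 with tributyl[(Z)-2-ethoxyvinyl]stannane under the conditions of step 5 would give 3-(2,2-dimethoxyethyl)-5-[(Z)-2-ethoxyvinyl]-4H-pyran-4-one F1, a pyranone with two masked 2-oxoethyl arms. 1,2-Addition of (Z)-2-ethoxyvinyllithium (from (Z)-1-bromo-2-ethoxyethene and t-BuLi, THF, −78 °C) to the pyranone carbonyl would give 3-(2,2-dimethoxyethyl)-4,5-bis[(Z)-2-ethoxyvinyl]-4H-pyran-4-ol F2. Dilute aqueous HCl in THF would then ionise the carbinol and unmask all three aldehydes to 2-[3,5-bis(2-oxoethyl)-4H-pyran-4-ylidene]acetaldehyde F3, which would not be isolated. The enol of either arm (the two are equivalent) should condense with the ylidene-acetaldehyde carbon in an intramolecular aldol condensation, closing the five-membered ring with the formyl group at C7 and giving 14 directly.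

Step 11. The arylacetaldehyde may enolise and self-condense under the organozinc conditions, some alkenyl transfer to the C7 formyl group may compete, and facial discrimination of an α-unbranched aldehyde may be poor. The fallback sets out from 14 (with iodide 18) and comes back at 21. It replaces the zinc addition by a catalytic asymmetric Nozaki–Hiyama–Kishi coupling (CrCl2 with a chiral oxazoline–sulfonamide ligand, NiCl2 as co-catalyst, Mn, Cp2ZrCl2, LiCl, MeCN). This is a non-basic organochromium addition that is selective for the more electrophilic aldehyde, with the ligand enantiomer chosen for Re-face delivery. This fallback makes no new compound (F0).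

Step 2. The acetal may ionise during ring closure, and the 1,4-related hydroxymethylene and acetal carbons may then close to a 3-acylfuran (Paal–Knorr-type diversion) in place of the pyranone. The fallback carries the side chain as an allyl group through ring formation and unmasks it afterwards; it sets out from acetal 2 and comes back at pyranone 5. Commercial hex-5-en-2-one F4 is heated in 2 to give (E)-1-(dimethylamino)hepta-1,6-dien-3-one F5. Claisen formylation (KOtBu, HCO2Et) gives 1-(dimethylamino)-4-(hydroxymethylidene)hepta-1,6-dien-3-one F6, not isolated, which TFA in CH2Cl2 would cyclise to 3-allyl-4H-pyran-4-one F7. Lemieux–Johnson cleavage (OsO4 cat., NaIO4, 2,6-lutidine, dioxane/water) would give 2-(4-oxo-4H-pyran-3-yl)acetaldehyde F8, and CH(OMe)3, MeOH, PPTS would convert it into 5.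

**Further compounds**

F1 | step 7 | 3-(2,2-dimethoxyethyl)-5-[(Z)-2-ethoxyvinyl]-4H-pyran-4-one | COC(OC)Cc1cocc(/C=C\OCC)c1=O
F2 | step 7 | 3-(2,2-dimethoxyethyl)-4,5-bis[(Z)-2-ethoxyvinyl]-4H-pyran-4-ol | CCO/C=C\C1(O)C(CC(OC)OC)=COC=C1/C=C\OCC
F3 | step 7 | 2-[3,5-bis(2-oxoethyl)-4H-pyran-4-ylidene]acetaldehyde | O=CC=C1C(CC=O)=COC=C1CC=O
F0 | step 11 | none | none
F4 | step 2 | hex-5-en-2-one | CC(=O)CCC=C
F5 | step 2 | (E)-1-(dimethylamino)hepta-1,6-dien-3-one | CN(C)/C=C/C(=O)CCC=C
F6 | step 2 | 1-(dimethylamino)-4-(hydroxymethylidene)hepta-1,6-dien-3-one | CN(C)/C=C/C(=O)C(=CO)CC=C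
F7 | step 2 | 3-allyl-4H-pyran-4-one | C=CCc1coccc1=O
F8 | step 2 | 2-(4-oxo-4H-pyran-3-yl)acetaldehyde | O=CCc1coccc1=O
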